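The readings stem from a simulated flask with made-up constants, and the scatter is random.

We start by adding the two columns of Wednesday's run: at 10.0 min they fall short of the charge by 4.90 %, about the initiator loading of 5 mol%. We read this as each initiator starting one living end and putting one monomer into a chain, and each end finally taking one monomer into a dead end that neither column counts. If growth and death both use one living end and one free monomer, their ratio does not depend on concentration. Integrating one rate against the other then gives, with I the initiator loading and ν the chain length (monomer added to chains per end that dies), the ceiling y: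

y = I + Iν

in all of them: initiator 5 mol%

| run | free monomer | temperature | remark | time |
|---|---|---|---|---|
| Saturday's | 0.50 M | 20 °C | run made earlier |  |
| Wednesday's | 2 M | 48 °C | run made earlier |  |
| delta | 1.0 M | 40 °C |  | 15 min |
| zeta | 1.0 M | 70 °C |  | 15 min |
| theta | 1.0 M | 25 °C |  | 15 min |
| epsilon | 1.0 M | 55 °C |  | 15 min |

| run | time / min | monomer in chains / % | free monomer / % |
|---|---|---|---|
| Saturday's | 4.00 | 49.2 | 48.3 |
| Saturday's | 10.0 | 70.4 | 26.5 |
| Saturday's | 15.0 | 77.0 | 19.8 |
| Saturday's | 25.0 | 83.2 | 12.0 |
| Saturday's | 40.0 | 87.6 | 7.5 |
| Saturday's | 50.0 | 88.9 | 6.6 |
| Wednesday's | 1.33 | 36.6 | 58.3 |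
| Wednesday's | 2.50 | 36.6 | 58.9 |
| Wednesday's | 4.00 | 36.6 | 58.0 |
| Wednesday's | 6.00 | 36.7 | 59.0 |
| Wednesday's | 10.0 | 36.7 | 58.4 |
| Wednesday's | 20.0 | 36.6 | 58.7 |

(scatter of a reading: 0.3 percentage points)



- the flask that comes out highest in amount of monomer in chains, in percent of the free monomer charged, or "all alike" when all lie within 1.5 percentage points (delta / zeta / theta / epsilon / all alike)
- monomer in chains at the end, in percent of the free monomer charged, delta
- monomer in chains at the end, in percent of the free monomer charged, zeta
- monomer in chains at the end, in percent of the free monomer charged, theta
- monomer in chains at the end, in percent of the free monomer charged, epsilon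

Wednesday's run has stopped, so it gives ν = 6.34 at 48 °C. Saturday's run is still moving, so we divide its chain monomer beyond I by its gap at the last reading, which gives 18.6 at 20 °C. These readings, taken on a straight line of ln ν against reciprocal temperature, give an energy difference of 30.2 kJ/mol. At theta's temperature, the chain length ν, monomer added per end that dies, comes to 15.2.

Two extreme flasks can be reckoned in the head. If the ends never died, no dead end would form, and chains would in the end take the whole charge:

y = 100 %

If the ends finish their lives in time, the ceiling holds:

delta 47.3 %, zeta 20.4 %, theta 80.8 %, epsilon 29.9 %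

Wednesday's run was flat by 1.33 min, far shorter than the 15 min of our flasks, so we expect delta, epsilon and zeta on their ceilings. Theta holds twice Saturday's charge and is warmer, yet Saturday's run was still rising between 25.0 min and 40.0 min. We therefore put theta just under its ceiling, and still highest.

The forecast says “Wednesday's flat readings indicate equilibrium” and gives 51 % for delta, 0.3 % for zeta, 87 % for theta and 2.2 % for epsilon, with theta highest. Ours differs: theta lower, zeta and epsilon higher.

The flasks give 47.0 % for delta, 20.3 % for zeta, 77.9 % for theta and 29.8 % for epsilon, with theta highest.

    free monomer + initiator → living end + monomer in chains (k = 0.170 /M/s, Ea = 39.0 kJ/mol)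
    free monomer + living end → monomer in chains + living end, rate k2*[living end]*[free monomer] (k = 0.210 /M/s, Ea = 38.0 kJ/mol)
    living end + free monomer → dead end (k = 0.0140 /M/s, Ea = 68.0 kJ/mol)
    (constants at 25 °C)

In theta, half of the starting of ends up to the asked time was done by 0.0694 min, far sooner than half of the dying, by 1.21 min. At 15.0 min theta still held 0.00139 M of living end, and by 150 min it stood at 80.0 %, against our ceiling of 80.8 %. The same ν with 2 mol% of initiator at theta's temperature gives a ceiling of 32.3 %, and that neighbour flask stands at 32.0 %.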